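(All runs are simulated on assumed constants, noise included.)

In a closed flask the L charged stays among its forms, so each extra mM of charge can be followed as a share: how much of it appears as X at the peak.

| setting | cedar | birch | flask |
|---|---|---|---|
| L | 10 mM | 15 mM | 20 mM |
| remark | run made earlier | run made earlier |  |
| time |  |  | 8.0 d |

| run | time / d | X / % |
|---|---|---|
| cedar | 0.625 | 44.1 |
| cedar | 1.25 | 47.0 |
| cedar | 2.50 | 43.4 |
| cedar | 5.00 | 39.4 |
| cedar | 10.0 | 27.9 |
| birch | 0.625 | 50.4 |
| birch | 1.25 | 52.3 |
| birch | 2.50 | 55.0 |
| birch | 5.00 | 51.9 |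
| birch | 10.0 | 44.2 |

(each reading ± 1 percentage point)

- the moment within 8.0 d at which there is most X
- the amount of X, in percent of the L charged, at that time

The highest readings are 47.0 % for cedar and 55.0 % for birch, which gives 71.0 %. This m is the marginal yield (differential yield), the rise in highest X, in mM, divided by the rise in charge. It is a reading, and each of its two inputs carries a scatter of 1 percentage point.

Turn the question round. For the flask at 20 mM to give a share of X no better than birch, m would have to sink to birch's own share, since an extra mM yielding less than the average pulls the average down. The reading stands 16 points above that share. Carrying m up from birch, I reckon 59.0 % for the flask, at a time after 2.50 d, as the highest reading moved later from cedar to birch.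

The forecast says 60 % at 2.5 d, noting that “The peak moves later with charge”. My figure is lower.

The flask gives 60.2 % at 2.84 d.

    2 L → J (k = 9.40 × 10⁻⁴ M⁻¹ s⁻¹)
    X ⇌ G (k = 1.60 × 10⁻⁵ s⁻¹)
    L ⇌ X (K = 0.860, k = 1.10 × 10⁻⁴ s⁻¹)
    L → Z (k = 8.30 × 10⁻⁹ s⁻¹)
    L ⇌ G (K = 2.90, k = 5.00 × 10⁻⁵ s⁻¹)
    Q ⇌ X, rate k6*(cs6 - [X]) while solid is left; crystals form when [X] > cs6 (solubility = 1.00 mM, k = 2.60 × 10⁻⁴ s⁻¹)

That is 1.2 points above my 59.0 %, and the marginal yield from birch's reading to the flask comes to 75.8 %, against the 71.0 % carried. Now take a neighbour flask, like this one but charged with 8.0 mM of L, the time held. Carrying m down from cedar's reading gives 41.0 % for that neighbour flask. The simulation of that neighbour flask gives a highest X of 41.2 %.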